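The route rests on the C6–C7 bond, which belongs to both the cyclodeca-4-ene and the γ-lactone. An acyclic chain ending in a C6 enal and a C7=C11 2-(bromomethyl)acrylate is closed by a chromium(II)-mediated intramolecular Barbier (Nozaki–Hiyama) allylation. One operation forms C6–C7, closes the ten-membered ring, sets C6 and C7, moves the alkene to the exocyclic C11=C13 position and lactonises O6 onto C12. The step exploits the homoallylic array O6–C6–C7–C11=C13 at the fusion of carbocycle and α-methylene-γ-butyrolactone. The precursor already carries the C8 silyl ether, the 1,10-epoxide and the C2 and C15 silyl ethers; the angelate is introduced afterwards.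

Key step: step 15

Remark: germacrane numbering (C1–C15) is used for every intermediate; the sense of induction of (S)-TRIP in step 5 is assumed by analogy with aryl and alkenyl aldehydes and is to be checked on the first sample (Mosher esters).

Step 1
Reactants: 1 (R)-glycidol; 2 lithium acetylide–ethylenediamine complex
Product: 3 (S)-pent-4-yne-1,2-diol
Conditions: 2 (3 equiv), DMSO, 0 °C → rt; aq. NH4Cl
Reagents that add atoms: none
Why: SN2 epoxide opening by the acetylide at the unsubstituted carbon leaves the stereocentre (future C8) untouched, and the Payne rearrangement of the glycidol alkoxide is degenerate and cannot erode the configuration.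

Step 2
Reactants: 3 (S)-pent-4-yne-1,2-diol
Product: 4 (S)-4,5-bis(triethylsilyloxy)pent-1-yne
Conditions: TESCl (2.3 equiv), imidazole, CH2Cl2, 0 °C → rt
Reagents that add atoms: chlorotriethylsilane CC[Si](Cl)(CC)CC
Why: routine bis-silylation; the primary TES ether is the latent C7 aldehyde and the secondary one protects O8.

Step 3
Reactants: 4 (S)-4,5-bis(triethylsilyloxy)pent-1-yne
Product: 7 (S,E)-3-methyl-5,6-bis(triethylsilyloxy)hex-2-en-1-ol, via alkenyldimethylalane 5 (not isolated), via lithium alkenylaluminate 6 (not isolated)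
Conditions: AlMe3 (2.5 equiv), Cp2ZrCl2 (0.25 equiv), CH2Cl2, 0 °C → rt; n-BuLi, THF, −78 °C; (CH2O)n, −78 °C → rt
Reagents that add atoms: trimethylaluminium C[Al](C)C; paraformaldehyde (formaldehyde unit) C=O
Why: Negishi zirconium-catalysed carboalumination adds Me–Al syn and regioselectively across the terminal alkyne, and hydroxymethylation of the ate complex with retention gives the E-trisubstituted C1=C10 alkene carrying the C14 methyl.

Step 4
Reactants: 7 (S,E)-3-methyl-5,6-bis(triethylsilyloxy)hex-2-en-1-ol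
Product: 8 (S,E)-3-methyl-5,6-bis(triethylsilyloxy)hex-2-enal
Conditions: MnO2 (15 equiv), CH2Cl2, rt
Reagents that add atoms: none
Why: MnO2 allylic oxidation touches only the allylic primary alcohol and keeps the alkene geometry and the silyl ethers.

Step 5
Reactants: 8 (S,E)-3-methyl-5,6-bis(triethylsilyloxy)hex-2-enal; 9 allenylboronic acid pinacol ester
Product: 10 (4S,5E,8S)-6-methyl-8,9-bis(triethylsilyloxy)non-5-en-1-yn-4-ol
Conditions: 9 (1.5 equiv), (S)-TRIP (5 mol %), 4 Å MS, toluene, −20 °C; aq. NaHCO3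
Reagents that add atoms: none
Why: chiral phosphoric acid-catalysed propargylation through a closed six-membered SE2′ transition state sets C2 (2S) under catalyst control, the C8 centre being too remote to interfere.

Step 6
Reactants: 10 (4S,5E,8S)-6-methyl-8,9-bis(triethylsilyloxy)non-5-en-1-yn-4-ol
Product: 11 (1S)-1-{(2R,3R)-3-[(2S)-2,3-bis(triethylsilyloxy)propyl]-3-methyloxiran-2-yl}but-3-yn-1-ol
Conditions: mCPBA (1.2 equiv), NaHCO3, CH2Cl2, 0 °C
Reagents that add atoms: meta-chloroperoxybenzoic acid OOC(=O)c1cccc(Cl)c1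
Why: in this hydroxyl-directed (Henbest-type) peracid epoxidation, allylic 1,3-strain from the C14 methyl cis to C2 holds C2–H in the alkene plane, so the hydrogen-bonded peracid should deliver oxygen to one face and give the threo (1R,10R) epoxy alcohol, the alkyne being inert.

Step 7
Reactants: 11 epoxy alcohol
Product: 12 tert-butyl{[(1S)-1-{(2R,3R)-3-[(2S)-2,3-bis(triethylsilyloxy)propyl]-3-methyloxiran-2-yl}but-3-yn-1-yl]oxy}dimethylsilane
Conditions: TBSCl, imidazole, DMAP (cat.), DMF, rt
Reagents that add atoms: tert-butyldimethylsilyl chloride CC(C)(C)[Si](C)(C)Cl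
Why: silylation of the only free hydroxyl under mildly basic conditions that leave the epoxide alone.

Step 8
Reactants: 12 TBS ether
Product: 14 (5S)-5-[(tert-butyldimethylsilyl)oxy]-5-{(2R,3R)-3-[(2S)-2,3-bis(triethylsilyloxy)propyl]-3-methyloxiran-2-yl}pent-2-yn-1-ol, via lithium acetylide 13 (not isolated)
Conditions: n-BuLi (1.1 equiv), THF, −78 °C; (CH2O)n, −78 °C → rt
Reagents that add atoms: paraformaldehyde (formaldehyde unit) C=O
Why: hydroxymethylation of the lithium acetylide introduces C6 as a propargylic alcohol, and the epoxide is not opened by an acetylide in the absence of a Lewis acid.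

Step 9
Reactants: 14 propargylic alcohol
Product: 16 (2Z,5S)-5-[(tert-butyldimethylsilyl)oxy]-3-iodo-5-{(2R,3R)-3-[(2S)-2,3-bis(triethylsilyloxy)propyl]-3-methyloxiran-2-yl}pent-2-en-1-ol, via cyclic alkenylaluminate 15 (not isolated)
Conditions: Red-Al (1.6 equiv), THF, 0 °C; EtOAc; I2, THF, −78 → 0 °C
Reagents that add atoms: iodine II
Why: hydroxyl-directed trans-hydroalumination (Corey) places Al on C4 and H on C5 in a five-membered alkoxyaluminate, and iodinolysis with retention gives the Z-iodide with C3 and C6 trans, the geometry of the target C4=C5 bond.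

Step 10
Reactants: 17 (tributylstannyl)methanol
Product: 18 tributyl{[(tert-butyldimethylsilyl)oxy]methyl}stannane
Conditions: TBSCl, imidazole, CH2Cl2, rt
Reagents that add atoms: tert-butyldimethylsilyl chloride CC(C)(C)[Si](C)(C)Cl
Why: routine silylation turns the commercial hydroxymethylstannane into the protected C15 donor.

Step 11
Reactants: 16 Z-iodo allylic alcohol; 18 tributyl{[(tert-butyldimethylsilyl)oxy]methyl}stannane
Product: 19 (2Z,5S)-5-[(tert-butyldimethylsilyl)oxy]-3-{[(tert-butyldimethylsilyl)oxy]methyl}-5-{(2R,3R)-3-[(2S)-2,3-bis(triethylsilyloxy)propyl]-3-methyloxiran-2-yl}pent-2-en-1-ol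
Conditions: 18 (1.5 equiv), Pd(PPh3)4 (10 mol %), CuI (20 mol %), 1,4-dioxane, 90 °C
Reagents that add atoms: none
Why: Stille coupling of an α-alkoxymethylstannane (Kosugi-type hydroxymethyl transfer, the α-oxygen favouring transfer of CH2OR over butyl) replaces iodine with retention of geometry, so C15 ends cis to C6.

Step 12
Reactants: 19 allylic alcohol
Product: 20 (2Z,5S)-5-[(tert-butyldimethylsilyl)oxy]-3-{[(tert-butyldimethylsilyl)oxy]methyl}-5-{(2R,3R)-3-methyl-3-[(2S)-3-oxo-2-(triethylsilyloxy)propyl]oxiran-2-yl}pent-2-enal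
Conditions: (COCl)2 (5 equiv), DMSO (10 equiv), CH2Cl2, −78 → −30 °C; iPr2NEt, −78 → 0 °C
Reagents that add atoms: none
Why: Swern oxidation converts the free allylic alcohol into the enal and, by chlorosulfonium-induced cleavage, oxidises the primary TES ether directly to the C7 aldehyde, while secondary TES and the TBS ethers are expected to survive.

Step 13
Reactants: 20 dialdehyde; 21 methyl acrylate
Product: 22 methyl (4S)-3-hydroxy-2-methylidene-4-(triethylsilyloxy)-5-{(2R,3R)-3-[(1S,3Z)-1-[(tert-butyldimethylsilyl)oxy]-3-{[(tert-butyldimethylsilyl)oxy]methyl}-5-oxopent-3-en-1-yl]-2-methyloxiran-2-yl}pentanoate (both C7 epimers)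
Conditions: 21 (10 equiv), DABCO (1 equiv), MeOH (3 equiv), rt, 2–4 d
Reagents that add atoms: none
Why: the Morita–Baylis–Hillman reaction should occur at the electrophilic α-silyloxy aldehyde, the β,β-disubstituted enal being a poor MBH acceptor, and the unselective C7 carbinol is erased in the next step.

Step 14
Reactants: 22 MBH adduct
Product: 23 methyl (2Z,4S)-2-(bromomethyl)-4-(triethylsilyloxy)-5-{(2R,3R)-3-[(1S,3Z)-1-[(tert-butyldimethylsilyl)oxy]-3-{[(tert-butyldimethylsilyl)oxy]methyl}-5-oxopent-3-en-1-yl]-2-methyloxiran-2-yl}pent-2-enoate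
Conditions: NBS, Me2S, CH2Cl2, 0 °C → rt
Reagents that add atoms: N-bromosuccinimide BrN1C(=O)CCC1=O
Why: Corey–Kim-type activation of the MBH alcohol and SN2′ attack of bromide give the favoured (Z)-2-(bromomethyl)enoate under neutral conditions that tolerate the enal, epoxide and silyl ethers.

Step 15
Reactants: 23 bromo enoate enal
Product: 26 8-O-triethylsilyl-2,15-bis-O-(tert-butyldimethylsilyl)-1,10-epoxy-2,8,15-trihydroxygermacra-4,11(13)-dien-12,6-olide (stereocentres as in 31), via allylchromium(III) species 24 (not isolated), via chromium(III) alkoxide 25 (not isolated)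
Conditions: CrCl2 (10 equiv), THF–DMF 4:1, 2 mM (slow addition of 23), rt; then 45 °C; aq. NH4Cl
Reagents that add atoms: none
Why: Cr(II) inserts into the allylic C–Br bond by two one-electron transfers to give allylchromium 24, which adds to the C6 aldehyde with allylic transposition (SE2′) through a chair-like six-membered transition state, forming C6–C7 and moving the alkene to C11=C13; alkoxide 25 then attacks the C12 methyl ester to release the α-methylene-γ-butyrolactone. The closest known reaction type is the Nozaki–Hiyama (Barbier-type) lactone synthesis from 2-(bromomethyl)acrylates and aldehydes, in its intramolecular medium-ring form used for germacranolide carbocycles. The cyclodecene closes by a 10-exo-trig carbonyl addition and the lactone by a 5-exo-trig acyl substitution. C7 is controlled by the C8 stereocentre: with C8–H eclipsing the allyl unit (allylic 1,3-strain) the aldehyde approaches anti to the OSiEt3 group, on the face that carries the C9 tether; C6 is then set relative to C7 by the chair in which the C5 vinyl residue and C8 are both pseudo-equatorial after 1,3-metallotropic equilibration of the allylchromium, giving the anti adduct and hence the trans-fused lactone. The step needs γ- over α-attack, 1,2- over 1,4-addition to the enal and ring closure over oligomerisation; the cyclic transition state, the hard allylchromium nucleophile, high dilution and the turn elements in the chain (C4=C5 alkene, epoxide) are relied on for these.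

Step 16
Reactants: 26 silylated lactone
Product: 27 2,15-bis-O-(tert-butyldimethylsilyl)-1,10-epoxy-2,8,15-trihydroxygermacra-4,11(13)-dien-12,6-olide (stereocentres as in 31)
Conditions: HF·pyridine, pyridine, THF, 0 °C
Reagents that add atoms: none
Why: selective desilylation, the secondary TES ether being cleaved by buffered HF much faster than either TBS ether, so only O8 is freed.

Step 17
Reactants: 27 C8 alcohol; 28 angelic acid
Product: 30 8-O-angeloyl-2,15-bis-O-(tert-butyldimethylsilyl)-1,10-epoxy-2,8,15-trihydroxygermacra-4,11(13)-dien-12,6-olide (stereocentres as in 31), via angelic 2,4,6-trichlorobenzoic anhydride 29 (not isolated)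
Conditions: 28, 2,4,6-Cl3C6H2COCl, Et3N, toluene, rt; then 27, 80 °C (no DMAP)
Reagents that add atoms: none
Why: Yamaguchi esterification through the mixed anhydride acylates the hindered secondary alcohol, and omitting DMAP is intended to suppress angelate-to-tiglate isomerisation.

Step 18
Reactants: 30 bis-TBS angelate
Product: 31 (1R,2S,6R,7R,8S,10R)-8-angeloyloxy-1,10-epoxy-2,15-dihydroxygermacra-4,11(13)-dien-12,6-olide (EANPDB:COMP_00180)
Conditions: Et3N·3HF, MeCN–THF, rt → 40 °C
Reagents that add atoms: none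
Why: nearly neutral fluoride desilylation removes both TBS ethers and should spare the epoxide, the methylene lactone and the angelate geometry.

Compound list
1 | (R)-glycidol | OC[C@@H]1CO1 | starting material
2 | lithium acetylide–ethylenediamine complex | [Li]C#C.NCCN | starting material
3 | (S)-pent-4-yne-1,2-diol | C#CC[C@H](O)CO | intermediate
4 | (S)-4,5-bis(triethylsilyloxy)pent-1-yne | C#CC[C@H](O[Si](CC)(CC)CC)CO[Si](CC)(CC)CC | intermediate
5 | (S,E)-dimethyl[2-methyl-4,5-bis(triethylsilyloxy)pent-1-enyl]alane | C[Al](C)/C=C(\C)C[C@H](O[Si](CC)(CC)CC)CO[Si](CC)(CC)CC | intermediate (not isolated)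
6 | lithium butyl(dimethyl)alkenylaluminate of 5 | [Li+].CCCC[Al-](C)(C)/C=C(\C)C[C@H](O[Si](CC)(CC)CC)CO[Si](CC)(CC)CC | intermediate (not isolated)
7 | (S,E)-3-methyl-5,6-bis(triethylsilyloxy)hex-2-en-1-ol | OC/C=C(\C)C[C@H](O[Si](CC)(CC)CC)CO[Si](CC)(CC)CC | intermediate
8 | (S,E)-3-methyl-5,6-bis(triethylsilyloxy)hex-2-enal | O=C/C=C(\C)C[C@H](O[Si](CC)(CC)CC)CO[Si](CC)(CC)CC | intermediate
9 | allenylboronic acid pinacol ester | C=C=CB1OC(C)(C)C(C)(C)O1 | starting material
10 | (4S,5E,8S)-6-methyl-8,9-bis(triethylsilyloxy)non-5-en-1-yn-4-ol | C#CC[C@H](O)/C=C(\C)C[C@H](O[Si](CC)(CC)CC)CO[Si](CC)(CC)CC | intermediate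
11 | (1S)-1-{(2R,3R)-3-[(2S)-2,3-bis(triethylsilyloxy)propyl]-3-methyloxiran-2-yl}but-3-yn-1-ol | C#CC[C@H](O)[C@H]1O[C@]1(C)C[C@H](O[Si](CC)(CC)CC)CO[Si](CC)(CC)CC | intermediate
12 | TBS ether of 11 at O2 | C#CC[C@H](O[Si](C)(C)C(C)(C)C)[C@H]1O[C@]1(C)C[C@H](O[Si](CC)(CC)CC)CO[Si](CC)(CC)CC | intermediate
13 | lithium acetylide of 12 | [Li]C#CC[C@H](O[Si](C)(C)C(C)(C)C)[C@H]1O[C@]1(C)C[C@H](O[Si](CC)(CC)CC)CO[Si](CC)(CC)CC | intermediate (not isolated)
14 | propargylic alcohol (C6 hydroxymethylated alkyne; C2–OTBS, 1,10-epoxide, C7/C8 bis-OTES) | OCC#CC[C@H](O[Si](C)(C)C(C)(C)C)[C@H]1O[C@]1(C)C[C@H](O[Si](CC)(CC)CC)CO[Si](CC)(CC)CC | intermediate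
15 | sodium cyclic alkenylaluminate (2,2-bis(2-methoxyethoxy)-2,5-dihydro-1,2-oxaluminol-2-uide, C4–Al) | [Na+].COCCO[Al-]1(OCCOC)OCC=C1C[C@H](O[Si](C)(C)C(C)(C)C)[C@H]2O[C@]2(C)C[C@H](O[Si](CC)(CC)CC)CO[Si](CC)(CC)CC | intermediate (not isolated)
16 | (2Z,5S)-3-iodo allylic alcohol (I on C4 cis to C6; C2–OTBS, 1,10-epoxide, C7/C8 bis-OTES) | OC/C=C(\I)C[C@H](O[Si](C)(C)C(C)(C)C)[C@H]1O[C@]1(C)C[C@H](O[Si](CC)(CC)CC)CO[Si](CC)(CC)CC | intermediate
17 | (tributylstannyl)methanol | CCCC[Sn](CCCC)(CCCC)CO | starting material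
18 | tributyl{[(tert-butyldimethylsilyl)oxy]methyl}stannane | CCCC[Sn](CCCC)(CCCC)CO[Si](C)(C)C(C)(C)C | intermediate
19 | (2Z,5S)-allylic alcohol with C15–OTBS cis to C6 (C2–OTBS, 1,10-epoxide, C7/C8 bis-OTES) | OC/C=C(\CO[Si](C)(C)C(C)(C)C)C[C@H](O[Si](C)(C)C(C)(C)C)[C@H]1O[C@]1(C)C[C@H](O[Si](CC)(CC)CC)CO[Si](CC)(CC)CC | intermediate
20 | dialdehyde (C6 enal and C7 α-triethylsilyloxy aldehyde) | O=C/C=C(\CO[Si](C)(C)C(C)(C)C)C[C@H](O[Si](C)(C)C(C)(C)C)[C@H]1O[C@]1(C)C[C@H](O[Si](CC)(CC)CC)C=O | intermediate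
21 | methyl acrylate | C=CC(=O)OC | starting material
22 | Morita–Baylis–Hillman adduct at C7 (both C7 epimers) | O=C/C=C(\CO[Si](C)(C)C(C)(C)C)C[C@H](O[Si](C)(C)C(C)(C)C)[C@H]1O[C@]1(C)C[C@H](O[Si](CC)(CC)CC)C(O)C(=C)C(=O)OC | intermediate
23 | (Z)-2-(bromomethyl)enoate enal (cyclisation precursor) | O=C/C=C(\CO[Si](C)(C)C(C)(C)C)C[C@H](O[Si](C)(C)C(C)(C)C)[C@H]1O[C@]1(C)C[C@H](O[Si](CC)(CC)CC)/C=C(\CBr)C(=O)OC | intermediate
24 | allylchromium(III) dichloride derived from 23 (solvent ligands omitted) | O=C/C=C(\CO[Si](C)(C)C(C)(C)C)C[C@H](O[Si](C)(C)C(C)(C)C)[C@H]1O[C@]1(C)C[C@H](O[Si](CC)(CC)CC)/C=C(\C[Cr](Cl)Cl)C(=O)OC | intermediate (not isolated)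
25 | chromium(III) alkoxide of the ten-membered C6-hydroxy methyl ester | COC(=O)C(=C)[C@@H]1[C@@H](O[Si](CC)(CC)CC)C[C@@]2(C)O[C@@H]2[C@@H](O[Si](C)(C)C(C)(C)C)C/C(CO[Si](C)(C)C(C)(C)C)=C/[C@H]1O[Cr](Cl)Cl | intermediate (not isolated)
26 | 8-O-TES-2,15-bis-O-TBS-1,10-epoxy-2,8,15-trihydroxygermacra-4,11(13)-dien-12,6-olide | C=C1C(=O)O[C@@H]2/C=C(\CO[Si](C)(C)C(C)(C)C)C[C@H](O[Si](C)(C)C(C)(C)C)[C@H]3O[C@]3(C)C[C@H](O[Si](CC)(CC)CC)[C@@H]12 | intermediate
27 | 2,15-bis-O-TBS-1,10-epoxy-2,8,15-trihydroxygermacra-4,11(13)-dien-12,6-olide | C=C1C(=O)O[C@@H]2/C=C(\CO[Si](C)(C)C(C)(C)C)C[C@H](O[Si](C)(C)C(C)(C)C)[C@H]3O[C@]3(C)C[C@H](O)[C@@H]12 | intermediate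
28 | angelic acid [(Z)-2-methylbut-2-enoic acid] | C/C=C(/C)C(=O)O | starting material
29 | angelic 2,4,6-trichlorobenzoic anhydride | C/C=C(/C)C(=O)OC(=O)c1c(Cl)cc(Cl)cc1Cl | intermediate (not isolated)
30 | 8-O-angeloyl-2,15-bis-O-TBS-1,10-epoxy-2,8,15-trihydroxygermacra-4,11(13)-dien-12,6-olide | C=C1C(=O)O[C@@H]2/C=C(\CO[Si](C)(C)C(C)(C)C)C[C@H](O[Si](C)(C)C(C)(C)C)[C@H]3O[C@]3(C)C[C@H](OC(=O)/C(C)=C\C)[C@@H]12 | intermediate
31 | (1R,2S,6R,7R,8S,10R)-8-angeloyloxy-1,10-epoxy-2,15-dihydroxygermacra-4,11(13)-dien-12,6-olide (EANPDB:COMP_00180) | C=C1C(=O)O[C@@H]2/C=C(\CO)C[C@H](O)[C@H]3O[C@]3(C)C[C@H](OC(=O)/C(C)=C\C)[C@@H]12 | target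

Total step count: 18. Longest linear sequence: 17 steps (steps 1–9 and 11–18; step 10 is a one-step side branch).

Steps most likely to fail

Step 15. Ring closure may be outrun by intermolecular coupling or reductive (pinacol) dimerisation of the enal under stoichiometric Cr(II), or the face selectivity at C7 may be insufficient. The fallback sets out from 22 and generates the allyl nucleophile catalytically at low stationary concentration. Compound 22 is acetylated (Ac2O, pyridine, DMAP, 0 °C) to the Morita–Baylis–Hillman acetate F1. F1 is then cyclised under high dilution by palladium-catalysed umpolung allylation (Pd(PPh3)4 cat., InI, THF–DMF): the π-allylpalladium complex is reduced by In(I) to an allylindium(III) species, which adds to the C6 aldehyde through a six-membered transition state and lactonises. The route is rejoined at 26.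

Step 13. The slow amine-catalysed reaction may lose chemoselectivity between the two aldehydes, scramble the enal geometry by reversible conjugate addition, or epimerise C8. The fallback sets out from 19 and keeps C6 masked until the bromide is in place. The C6 hydroxyl is converted under neutral conditions (2-(4-methoxybenzyloxy)-4-methylquinoline, MeOTf, MgO, PhCF3) into the PMB ether F2. Swern oxidation then transforms only the primary TES ether into the C7 aldehyde F3. The MBH reaction with 21 gives the adduct F4, and NBS/Me2S gives the bromo enoate F5. DDQ (CH2Cl2, pH 7 buffer) releases the allylic alcohol F6, and MnO2 oxidises F6 to 23.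

Step 11. Transfer of the sp3 silyloxymethyl group from tin may be too slow, so that protodeiodination or butyl transfer takes over. The fallback sets out from 16 and avoids palladium and tin. Compound 16 is alkylated (NaH, 2-(bromomethyl)naphthalene, THF–DMF, 0 °C) to the 2-naphthylmethyl ether F7. Iodine–lithium exchange (t-BuLi, Et2O, −78 °C) and trapping of the alkenyllithium with paraformaldehyde give, with retention, the C15 alcohol F8. TBSCl/imidazole gives the silyl ether F9, and DDQ removes the naphthylmethyl group to return to 19.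

Further compounds
F1 | step 15 | Morita–Baylis–Hillman acetate of 22 (C7–OAc) | O=C/C=C(\CO[Si](C)(C)C(C)(C)C)C[C@H](O[Si](C)(C)C(C)(C)C)[C@H]1O[C@]1(C)C[C@H](O[Si](CC)(CC)CC)C(OC(C)=O)C(=C)C(=O)OC
F2 | step 13 | C6 4-methoxybenzyl ether of 19 | COc1ccc(COC/C=C(\CO[Si](C)(C)C(C)(C)C)C[C@H](O[Si](C)(C)C(C)(C)C)[C@H]2O[C@]2(C)C[C@H](O[Si](CC)(CC)CC)CO[Si](CC)(CC)CC)cc1
F3 | step 13 | C7 aldehyde with C6–OPMB | COc1ccc(COC/C=C(\CO[Si](C)(C)C(C)(C)C)C[C@H](O[Si](C)(C)C(C)(C)C)[C@H]2O[C@]2(C)C[C@H](O[Si](CC)(CC)CC)C=O)cc1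
F4 | step 13 | Morita–Baylis–Hillman adduct with C6–OPMB (both C7 epimers) | COc1ccc(COC/C=C(\CO[Si](C)(C)C(C)(C)C)C[C@H](O[Si](C)(C)C(C)(C)C)[C@H]2O[C@]2(C)C[C@H](O[Si](CC)(CC)CC)C(O)C(=C)C(=O)OC)cc1
F5 | step 13 | (Z)-2-(bromomethyl)enoate with C6–OPMB | COc1ccc(COC/C=C(\CO[Si](C)(C)C(C)(C)C)C[C@H](O[Si](C)(C)C(C)(C)C)[C@H]2O[C@]2(C)C[C@H](O[Si](CC)(CC)CC)/C=C(\CBr)C(=O)OC)cc1
F6 | step 13 | (Z)-2-(bromomethyl)enoate with free C6 allylic alcohol | OC/C=C(\CO[Si](C)(C)C(C)(C)C)C[C@H](O[Si](C)(C)C(C)(C)C)[C@H]1O[C@]1(C)C[C@H](O[Si](CC)(CC)CC)/C=C(\CBr)C(=O)OC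
F7 | step 11 | C6 2-naphthylmethyl ether of 16 | c1ccc2cc(COC/C=C(\I)C[C@H](O[Si](C)(C)C(C)(C)C)[C@H]3O[C@]3(C)C[C@H](O[Si](CC)(CC)CC)CO[Si](CC)(CC)CC)ccc2c1
F8 | step 11 | C15 alcohol with C6–O-(2-naphthylmethyl) | c1ccc2cc(COC/C=C(\CO)C[C@H](O[Si](C)(C)C(C)(C)C)[C@H]3O[C@]3(C)C[C@H](O[Si](CC)(CC)CC)CO[Si](CC)(CC)CC)ccc2c1
F9 | step 11 | C15–OTBS ether with C6–O-(2-naphthylmethyl) | c1ccc2cc(COC/C=C(\CO[Si](C)(C)C(C)(C)C)C[C@H](O[Si](C)(C)C(C)(C)C)[C@H]3O[C@]3(C)C[C@H](O[Si](CC)(CC)CC)CO[Si](CC)(CC)CC)ccc2c1
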